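**Strategy.** Everything rests on disconnecting the lower pyran ring (ring F) across C4–C4a and O1–C2. Ring D is a resorcinol: its C4a (para to the 7-OH) and the neighbouring phenolic oxygen form a 1,3-C,O-binucleophile. One operation, a boron-templated ortho-hydroxyalkylation, ortho-quinone methide formation and oxa-6π electrocyclisation, welds an α-methoxycinnamaldehyde (C2–C3–C4) onto the free resorcinol already attached to C4 of a benzylated guibourtinidol unit. Ring F emerges as a 3-methoxy-2H-chromene, the enol ether of a flavan-3-one, so hydrolysis and transfer hydrogenation under dynamic kinetic resolution then set the cis (2S,3S) centres by catalyst control before hydrogenolysis.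

Key step: step 8

Remark: rings A, B, C belong to the upper unit and rings D (benzo), E (catechol), F (pyran) to the lower unit, whose atoms carry the usual flavan numbers; acetophenone 1 and methoxyacetaldehyde 11 are taken as purchasable.

**Step 1**
Reactants: 1 1-[4-(benzyloxy)-2-hydroxyphenyl]ethan-1-one
Product: 2 1-[4-(benzyloxy)-2-(methoxymethoxy)phenyl]ethan-1-one
Conditions: NaH, MOMCl, DMF, 0 °C to rt
Reagents that add atoms: chloromethyl methyl ether, COCCl
Why: Williamson etherification of the sodium phenoxide gives the MOM ether, which masks the chelated ortho-OH so that the enone made next can be epoxidised without Algar–Flynn–Oyamada-type ring closure; no stereocentre is formed.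

**Step 2**
Reactants: 2 1-[4-(benzyloxy)-2-(methoxymethoxy)phenyl]ethan-1-one; 3 4-(benzyloxy)benzaldehyde
Product: 4 (E)-1-[4-(benzyloxy)-2-(methoxymethoxy)phenyl]-3-[4-(benzyloxy)phenyl]prop-2-en-1-one
Conditions: KOH, EtOH/THF, rt
Reagents that add atoms: none
Why: Claisen–Schmidt aldol condensation of the methyl ketone enolate with the non-enolisable aldehyde, the E1cB dehydration giving the thermodynamically favoured (E)-enone.

**Step 3**
Reactants: 4 (E)-chalcone
Product: 5 [4-(benzyloxy)-2-(methoxymethoxy)phenyl]{(2R,3S)-3-[4-(benzyloxy)phenyl]oxiran-2-yl}methanone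
Conditions: poly-L-leucine (cat.), urea–H2O2, DBU, THF, rt
Reagents that add atoms: hydrogen peroxide (used as its urea adduct), OO
Why: Juliá–Colonna nucleophilic epoxidation: the helical poly-L-leucine binds the enone and the hydroperoxide so that Weitz–Scheffer addition occurs on one enone face, which should give the trans-(2R,3S)-epoxy ketone and so fixes the absolute configuration of the whole upper unit.

**Step 4**
Reactants: 5 (2R,3S)-epoxy ketone
Product: 6 (2R,3R)-7-(benzyloxy)-2-[4-(benzyloxy)phenyl]-3-hydroxychroman-4-one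
Conditions: conc. HCl, MeOH/THF, 50 °C
Reagents that add atoms: none
Why: Acid cleaves the MOM acetal and the liberated phenol opens the epoxide in a 6-endo attack at the benzylic carbon, activated by the 4-benzyloxyphenyl group, with inversion, so the trans-epoxide becomes the 2,3-trans (2R,3R)-dihydroflavonol while the carbinol centre is carried over unchanged.

**Step 5**
Reactants: 6 (2R,3R)-dihydroflavonol
Product: 7 (2R,3S,4R)-7-(benzyloxy)-2-[4-(benzyloxy)phenyl]chromane-3,4-diol
Conditions: NaBH4, THF/EtOH, 0 °C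
Reagents that add atoms: none
Why: Borohydride reduction of the aryl ketone to give mainly the 3,4-trans diol (4R); the C4 configuration is of no consequence because C4 is ionised in step 6.

**Step 6**
Reactants: 7 flavan-3,4-diol; 8 resorcinol
Product: 9 (2R,3S,4S)-7-(benzyloxy)-2-[4-(benzyloxy)phenyl]-4-(2,4-dihydroxyphenyl)chroman-3-ol (2,3-trans-3,4-cis)
Conditions: resorcinol (6 equiv), BF3·OEt2 (0.5 equiv), 1,4-dioxane, 10 °C to rt; chromatography
Reagents that add atoms: none
Why: Friedel–Crafts alkylation as in biomimetic flavan-4-yl couplings: BF3 ionises the benzylic C4–OH to a cation stabilised by the para 7-benzyloxy group and resorcinol, in excess, attacks through its C4 (ortho and para to the hydroxyls); the 2,3-trans cation is expected to be captured on both faces, and the 3,4-cis adduct (aryl syn to the 3-OH, 4S) is separated from its C4 epimer by chromatography.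

**Step 7**
Reactants: 10 3,4-bis(benzyloxy)benzaldehyde; 11 methoxyacetaldehyde
Product: 12 (Z)-3-[3,4-bis(benzyloxy)phenyl]-2-methoxyprop-2-enal
Conditions: NaOH (aq.), MeOH, 0 °C to rt, slow addition of 11
Reagents that add atoms: none
Why: Crossed (Claisen–Schmidt) aldol condensation of the enolisable α-alkoxy aldehyde with the non-enolisable aryl aldehyde, slow addition suppressing self-condensation and E1cB dehydration giving the (Z)-enal with aryl trans to the formyl group.

**Step 8**
Reactants: 9 resorcinol adduct; 12 (Z)-α-methoxy enal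
Product: 15 (2R,3S,4S)-7-(benzyloxy)-2-[4-(benzyloxy)phenyl]-4-{2-[3,4-bis(benzyloxy)phenyl]-7-hydroxy-3-methoxy-2H-chromen-6-yl}chroman-3-ol (both C2 epimers of ring F), via benzodioxaborin 13 (not isolated), via ortho-quinone methide 14 (not isolated)
Conditions: PhB(OH)2 (2.2 equiv), EtCO2H (cat.), 12 (1.05 equiv), toluene, reflux, Dean–Stark
Reagents that add atoms: none
Why: Phenylboronic acid esterifies the C8a–OH of ring D and binds the aldehyde of 12, so that C4a (ortho to this oxygen, para to the 7-OH) attacks the carbonyl carbon through a six-membered transition state to give benzodioxaborin 13 (bond C4–C4a); heating expels phenylboronic acid to leave the 1-oxatriene (ortho-quinone methide) 14, which closes by thermal disrotatory oxa-6π electrocyclisation (bond O1–C2). The closest known reaction is the boronic-acid-mediated ortho-specific condensation of phenols with α,β-unsaturated aldehydes to 2H-chromenes, a formal [3+3] annulation. Ring F is thus closed by a pericyclic 6π ring closure, not by an ionic exo or endo attack. C2 is formed without control (both epimers), by design: it is α to the carbonyl unveiled in step 9, where it is equilibrated and fixed under catalyst control, and the C3 methoxy group installs the C3 oxygen at the ketone oxidation level. The step needs attack at C4a in preference to C8 and a single annulation: C8 is flanked by two oxygens, the 7-OH is crowded by the flavanyl group (and can be tied to the neighbouring 3-OH as a cyclic boronate), all other phenols are benzylated, and only a slight excess of 12 is used.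

**Step 9**
Reactants: 15 3-methoxy-2H-chromene (C2 epimers)
Product: 17 (2R,3S,4S)-7-(benzyloxy)-2-[4-(benzyloxy)phenyl]-4-{(2S,3S)-2-[3,4-bis(benzyloxy)phenyl]-3,7-dihydroxychroman-6-yl}chroman-3-ol, via flavan-3-one 16 (not isolated)
Conditions: 0.5 M aq. HCl, THF, rt, degassed; then Et3N, HCO2H/Et3N (1:1), RuCl[(S,S)-TsDPEN](p-cymene) (2 mol %), DMF, 40 °C
Reagents that add atoms: water, O
Why: Aqueous acid hydrolyses the methyl enol ether to the flavan-3-one, whose C2 (α to the carbonyl, benzylic and O-substituted) epimerises under the amine while Noyori–Ikariya asymmetric transfer hydrogenation reduces one C2 epimer faster and on the face anti to the C2 aryl group (dynamic kinetic resolution), so the catalyst sets C3 as S and the cis relationship then fixes C2 as S, independently of the remote upper unit.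

**Step 10**
Reactants: 17 tetra-O-benzyl ether of the target
Product: 18 (2R,3S,4S)-2-(4-hydroxyphenyl)-4-[(2S,3S)-2-(3,4-dihydroxyphenyl)-3,7-dihydroxychroman-6-yl]chromane-3,7-diol (target)
Conditions: H2 (1 atm), Pd(OH)2/C, THF/MeOH, rt
Reagents that add atoms: none
Why: Heterogeneous hydrogenolysis of the four benzyl ethers under neutral conditions at ambient pressure, under which the cyclic benzylic C2–O1 bonds and all five stereocentres are untouched, should give the target.

**Compound list**

1 | 1-[4-(benzyloxy)-2-hydroxyphenyl]ethan-1-one | CC(=O)c1ccc(OCc2ccccc2)cc1O | starting material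
2 | 1-[4-(benzyloxy)-2-(methoxymethoxy)phenyl]ethan-1-one | CC(=O)c1ccc(OCc2ccccc2)cc1OCOC | intermediate
3 | 4-(benzyloxy)benzaldehyde | O=Cc1ccc(OCc2ccccc2)cc1 | starting material
4 | (E)-1-[4-(benzyloxy)-2-(methoxymethoxy)phenyl]-3-[4-(benzyloxy)phenyl]prop-2-en-1-one | O=C(/C=C/c1ccc(OCc2ccccc2)cc1)c1ccc(OCc2ccccc2)cc1OCOC | intermediate
5 | [4-(benzyloxy)-2-(methoxymethoxy)phenyl]{(2R,3S)-3-[4-(benzyloxy)phenyl]oxiran-2-yl}methanone | O=C(c1ccc(OCc2ccccc2)cc1OCOC)[C@@H]1O[C@H]1c1ccc(OCc2ccccc2)cc1 | intermediate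
6 | (2R,3R)-7-(benzyloxy)-2-[4-(benzyloxy)phenyl]-3-hydroxychroman-4-one | O=C1[C@H](O)[C@@H](c2ccc(OCc3ccccc3)cc2)Oc2cc(OCc3ccccc3)ccc21 | intermediate
7 | (2R,3S,4R)-7-(benzyloxy)-2-[4-(benzyloxy)phenyl]chromane-3,4-diol | O[C@H]1[C@H](O)[C@@H](c2ccc(OCc3ccccc3)cc2)Oc2cc(OCc3ccccc3)ccc21 | intermediate
8 | resorcinol (benzene-1,3-diol) | Oc1cccc(O)c1 | starting material
9 | (2R,3S,4S)-7-(benzyloxy)-2-[4-(benzyloxy)phenyl]-4-(2,4-dihydroxyphenyl)chroman-3-ol | O[C@@H]1[C@@H](c2ccc(OCc3ccccc3)cc2)Oc2cc(OCc3ccccc3)ccc2[C@@H]1c1ccc(O)cc1O | intermediate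
10 | 3,4-bis(benzyloxy)benzaldehyde | O=Cc1ccc(OCc2ccccc2)c(OCc2ccccc2)c1 | starting material
11 | methoxyacetaldehyde | COCC=O | starting material
12 | (Z)-3-[3,4-bis(benzyloxy)phenyl]-2-methoxyprop-2-enal | O=C/C(OC)=C/c1ccc(OCc2ccccc2)c(OCc2ccccc2)c1 | intermediate
13 | 2-phenyl-4H-1,3,2-benzodioxaborin built on ring D of 9: C8a–O–B(Ph)–O–C4H–C4a, C4 carrying the (Z)-1-methoxy-2-[3,4-bis(benzyloxy)phenyl]vinyl group (C4 epimers) | O[C@@H]1[C@@H](c2ccc(OCc3ccccc3)cc2)Oc2cc(OCc3ccccc3)ccc2[C@@H]1c1cc2C(/C(OC)=C/c3ccc(OCc4ccccc4)c(OCc4ccccc4)c3)OB(c3ccccc3)Oc2cc1O | intermediate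
14 | ortho-quinone methide (1-oxatriene) from 13: ring D as 6-alkylidenecyclohexa-2,4-dienone, C8a=O and C4a=C4H–C3(OMe)=C2H–aryl | O[C@@H]1[C@@H](c2ccc(OCc3ccccc3)cc2)Oc2cc(OCc3ccccc3)ccc2[C@@H]1C1=CC(=C/C(OC)=C/c2ccc(OCc3ccccc3)c(OCc3ccccc3)c2)C(=O)C=C1O | intermediate
15 | (2R,3S,4S)-7-(benzyloxy)-2-[4-(benzyloxy)phenyl]-4-{2-[3,4-bis(benzyloxy)phenyl]-7-hydroxy-3-methoxy-2H-chromen-6-yl}chroman-3-ol (both C2 epimers of ring F) | O[C@@H]1[C@@H](c2ccc(OCc3ccccc3)cc2)Oc2cc(OCc3ccccc3)ccc2[C@@H]1c1cc2C=C(OC)C(c3ccc(OCc4ccccc4)c(OCc4ccccc4)c3)Oc2cc1O | intermediate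
16 | 6-{(2R,3S,4S)-7-(benzyloxy)-2-[4-(benzyloxy)phenyl]-3-hydroxychroman-4-yl}-2-[3,4-bis(benzyloxy)phenyl]-7-hydroxychroman-3-one (C2 epimers, interconverting) | O[C@@H]1[C@@H](c2ccc(OCc3ccccc3)cc2)Oc2cc(OCc3ccccc3)ccc2[C@@H]1c1cc2CC(=O)C(c3ccc(OCc4ccccc4)c(OCc4ccccc4)c3)Oc2cc1O | intermediate
17 | (2R,3S,4S)-7-(benzyloxy)-2-[4-(benzyloxy)phenyl]-4-{(2S,3S)-2-[3,4-bis(benzyloxy)phenyl]-3,7-dihydroxychroman-6-yl}chroman-3-ol | O[C@@H]1[C@@H](c2ccc(OCc3ccccc3)cc2)Oc2cc(OCc3ccccc3)ccc2[C@@H]1c1cc2C[C@H](O)[C@H](c3ccc(OCc4ccccc4)c(OCc4ccccc4)c3)Oc2cc1O | intermediate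
18 | (2R,3S,4S)-2-(4-hydroxyphenyl)-4-[(2S,3S)-2-(3,4-dihydroxyphenyl)-3,7-dihydroxychroman-6-yl]chromane-3,7-diol | O[C@@H]1[C@@H](c2ccc(O)cc2)Oc2cc(O)ccc2[C@@H]1c1cc2C[C@H](O)[C@H](c3ccc(O)c(O)c3)Oc2cc1O | target

**Count and risks**

Total step count: 10. Longest linear sequence: 9 steps (steps 1 to 6, then 8, 9 and 10); step 7 is a one-step side branch.

Steps most likely to fail:

1. Step 8. The annulation may occur at C8 (between the two ring D oxygens) or twice, the resorcinol may be lost from C4 by acid-promoted retro-Friedel–Crafts cleavage in hot toluene, or the α-methoxy enal may be attacked too slowly. The fallback reverses the order of events, so that the annulation is run on a simple monophenol and the interflavanyl bond is made last. It sets out from 12 and 7 and comes back to the route at 18.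
 - Enal 12 and commercial 3-(benzyloxy)phenol, under the conditions of step 8, should give racemic 7-(benzyloxy)-2-[3,4-bis(benzyloxy)phenyl]-3-methoxy-2H-chromene F1. Here the single free OH and the para-directing benzyloxy group direct the annulation to one ortho position.
 - Acid hydrolysis gives 7-(benzyloxy)-2-[3,4-bis(benzyloxy)phenyl]chroman-3-one F2, which is reduced as in step 9 to (2S,3S)-7-(benzyloxy)-2-[3,4-bis(benzyloxy)phenyl]chroman-3-ol F3.
 - The cation from 7 (BF3·OEt2, CH2Cl2, low temperature) is then captured by C6 of F3. After separation of the 3,4-cis isomer this should give the penta-O-benzyl ether of the target F4.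
 - Hydrogenolysis of F4 (H2, Pd(OH)2/C) gives 18.

2. Step 6. Facial selectivity at the flavan-4-yl cation may be poor, with capture anti to the 3-OH (the 3,4-trans epimer) dominating, and a second alkylation of the product is possible. The fallback delivers the aryl group from a boron atom tethered to the 3-oxygen. It sets out from 7 and comes back at 9.
 - Commercial 4-bromoresorcinol is converted (MOMCl, iPr2NEt) into 1-bromo-2,4-bis(methoxymethoxy)benzene F5.
 - Bromine–lithium exchange and borylation (n-BuLi, B(OiPr)3, THF, −78 °C, aqueous work-up) give [2,4-bis(methoxymethoxy)phenyl]boronic acid F6.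
 - F6 is esterified in situ with the 3-OH of 7 and C4 is ionised (BF3·OEt2, CH2Cl2, −40 °C). The aryl group should then migrate from boron to C4 on the face of the 3-oxygen (Petasis-type intramolecular delivery with ipso substitution of boron). The product expected is the 2,3-trans-3,4-cis 7-(benzyloxy)-2-[4-(benzyloxy)phenyl]-4-[2,4-bis(methoxymethoxy)phenyl]chroman-3-ol F7.
 - HCl in MeOH removes both MOM groups and returns 9.

3. Step 9. C2 epimerisation may be slow relative to reduction, so that the dynamic resolution is incomplete; the sense or level of facial induction may be wrong (the mirror-image catalyst is then the first change); and the electron-rich ketone may be oxidised by air to a flavylium-type product. The fallback gives up catalyst control for substrate control plus separation. It sets out from 15 and comes back at 17.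
 - 15 is hydrolysed and ketone 16 is isolated under argon.
 - LiBH(s-Bu)3 (L-Selectride, excess, THF, −78 °C) delivers hydride anti to the C2 aryl group of each C2 epimer, the usual cis-selective reduction of flavan-3-ones.
 - This should give 17 together with its (2R,3R) ring F diastereomer F8. The two are diastereomers because of the upper unit and are separated by chromatography.

**Further compounds**

F1 | step 8 | 7-(benzyloxy)-2-[3,4-bis(benzyloxy)phenyl]-3-methoxy-2H-chromene (racemic) | COC1=Cc2ccc(OCc3ccccc3)cc2OC1c1ccc(OCc2ccccc2)c(OCc2ccccc2)c1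
F2 | step 8 | 7-(benzyloxy)-2-[3,4-bis(benzyloxy)phenyl]chroman-3-one | O=C1Cc2ccc(OCc3ccccc3)cc2OC1c1ccc(OCc2ccccc2)c(OCc2ccccc2)c1
F3 | step 8 | (2S,3S)-7-(benzyloxy)-2-[3,4-bis(benzyloxy)phenyl]chroman-3-ol | O[C@H]1Cc2ccc(OCc3ccccc3)cc2O[C@H]1c1ccc(OCc2ccccc2)c(OCc2ccccc2)c1
F4 | step 8 | penta-O-benzyl ether of the target (ring D 7-O-benzyl ether of 17) | O[C@@H]1[C@@H](c2ccc(OCc3ccccc3)cc2)Oc2cc(OCc3ccccc3)ccc2[C@@H]1c1cc2C[C@H](O)[C@H](c3ccc(OCc4ccccc4)c(OCc4ccccc4)c3)Oc2cc1OCc1ccccc1
F5 | step 6 | 1-bromo-2,4-bis(methoxymethoxy)benzene | COCOc1ccc(Br)c(OCOC)c1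
F6 | step 6 | [2,4-bis(methoxymethoxy)phenyl]boronic acid | COCOc1ccc(B(O)O)c(OCOC)c1
F7 | step 6 | 2,3-trans-3,4-cis 7-(benzyloxy)-2-[4-(benzyloxy)phenyl]-4-[2,4-bis(methoxymethoxy)phenyl]chroman-3-ol (bis-MOM ether of 9) | O[C@@H]1[C@@H](c2ccc(OCc3ccccc3)cc2)Oc2cc(OCc3ccccc3)ccc2[C@@H]1c1ccc(OCOC)cc1OCOC
F8 | step 9 | (2R,3R) ring F diastereomer of 17 | O[C@@H]1[C@@H](c2ccc(OCc3ccccc3)cc2)Oc2cc(OCc3ccccc3)ccc2[C@@H]1c1cc2C[C@@H](O)[C@@H](c3ccc(OCc4ccccc4)c(OCc4ccccc4)c3)Oc2cc1O
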